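Numbering (carotenoid): ring carbons C1 (CMe2), C2, C3 (CHOH), C4, C5 (C-O, Me), C6; C7 = ring alkene CH, C8 = O-CH, O1 = ring oxygen, chain C9 to C12'.
Cuts: C10-C11 (Suzuki-Miyaura, last C-C bond); then C3-C4 and C5-O1 together (Prins bicyclisation); then C5-C6 (Stille) and C7-C8 (alkynylation). This leaves an alkynyl ester, a silyl enal and the C10 dialdehyde.
Enabling feature: the 1,3-dioxygen pattern C3(OH)-C4H2-C5(O1) of the cyclohexane ring, with C5 tertiary and allylic to C6=C7, and the five-membered ring whose cis C6=C7 bond holds O1 (on C8) next to C5. An aldehyde at C3, an isopropenyl group C4=C5 and an oxygen on C8 therefore suffice.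
Forward: the open chain C3-C10 is assembled, the cyclohexane and dihydrofuran rings close in one step, and the tetraenal is joined last and reduced.
Stereochemistry: C8 from ligand-controlled alkynylation. C5 (with C3 as a relay) from the key step (chiral counter-anion, chair, anti addition). C3 is then reset to the axial 3S alcohol by oxidation and hindered-hydride reduction under control of the two axial methyl groups. Alkene geometries come from anti-carbomagnesiation, trans-hydroalumination, boron-Wittig olefination and stereoretentive couplings.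

Key step: step 10

Assumption: the antipodes of the ProPhenol ligand (step 5) and of the chiral acid (step 10) are those that give the drawn configurations; their sense of induction on these new substrates has to be established with both antipodes (Mosher ester analysis at C8, NOE contact between H8 and the C5 methyl group).

Step 1
Reactants: 1 methyl 3,3-dimethylpent-4-enoate
Product: 3 methyl 3,3-dimethyl-4-oxobutanoate, via secondary ozonide 2 (not isolated)
Conditions: O3, CH2Cl2, -78 °C; then Me2S, -78 °C to rt
Reagents that add atoms: ozone, [O-][O+]=O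
Why: Ozonolysis with reductive work-up cleaves the only C=C bond and gives a neopentyl aldehyde that cannot enolise.

Step 2
Reactants: 3 methyl 3,3-dimethyl-4-oxobutanoate
Product: 4 methyl 3,3-dimethylpent-4-ynoate
Conditions: dimethyl (1-diazo-2-oxopropyl)phosphonate, K2CO3, MeOH, 0 °C to rt
Reagents that add atoms: dimethyl (1-diazo-2-oxopropyl)phosphonate, COP(=O)(OC)C(=[N+]=[N-])C(C)=O
Why: Seyferth-Gilbert homologation in the Ohira-Bestmann variant turns a non-enolisable aldehyde into the terminal alkyne (C6, C7) under carbonate/methanol conditions that leave a methyl ester unchanged.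

Step 3
Reactants: 5 3-(trimethylsilyl)prop-2-yn-1-ol
Product: 7 (E)-2-methyl-3-(trimethylsilyl)prop-2-en-1-ol, via oxamagnesacycle 6 (not isolated)
Conditions: MeMgBr (3 equiv), CuI (10 mol %), THF, 0 °C to rt; then H2O
Reagents that add atoms: methylmagnesium bromide, C[Mg]Br
Why: Copper-catalysed anti-carbomagnesiation of a propargylic alkoxide delivers methyl to the carbon next to CH2O and leaves magnesium alpha to silicon in a five-membered chelate, so protonation places silicon trans to CH2OH (the later E C9=C10 bond).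

Step 4
Reactants: 7 (E)-2-methyl-3-(trimethylsilyl)prop-2-en-1-ol
Product: 8 (E)-2-methyl-3-(trimethylsilyl)prop-2-enal
Conditions: MnO2 (activated), CH2Cl2, rt
Reagents that add atoms: none
Why: Heterogeneous allylic alcohol oxidation with MnO2 stops at the enal and should not touch the alkene geometry or the vinylsilane.

Step 5
Reactants: 4 methyl 3,3-dimethylpent-4-ynoate; 8 (E)-2-methyl-3-(trimethylsilyl)prop-2-enal
Product: 10 methyl (6R,7E)-6-hydroxy-3,3,7-trimethyl-8-(trimethylsilyl)oct-7-en-4-ynoate, via methylzinc acetylide 9 (not isolated)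
Conditions: Me2Zn (3 equiv), ProPhenol ligand (2,6-bis{[2-(hydroxydiphenylmethyl)pyrrolidin-1-yl]methyl}-4-methylphenol, 20 mol %), Ph3P=O (40 mol %), toluene, 0 °C; 4 first, then 8
Reagents that add atoms: none
Why: Catalytic asymmetric alkynylation of an enal by an alkynylzinc within a dinuclear zinc-aminoalcohol catalyst forms C7-C8 and sets C8 (R) by ligand control of the aldehyde face, and the ester survives because no strong base is used.

Step 6
Reactants: 10 methyl (6R,7E)-6-hydroxy-3,3,7-trimethyl-8-(trimethylsilyl)oct-7-en-4-ynoate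
Product: 12 (4Z,6R,7E)-4-iodo-3,3,7-trimethyl-8-(trimethylsilyl)octa-4,7-diene-1,6-diol, via cyclic alkenylalanate 11 (not isolated)
Conditions: NaAlH2(OCH2CH2OMe)2 (4 equiv), THF, 0 °C to rt; EtOAc (destroys excess hydride); then I2 (1.0 equiv), -78 °C
Reagents that add atoms: iodine, II
Why: Alkoxide-directed trans-hydroalumination of the propargylic alcohol puts aluminium on the distal carbon C6 in a five-membered alanate, iodinolysis with retention leaves iodine cis to C8, the same hydride reduces the methyl ester to the C3 primary alcohol, and one equivalent of iodine at low temperature should spare the vinylsilane.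

Step 7
Reactants: 12 (4Z,6R,7E)-4-iodo-3,3,7-trimethyl-8-(trimethylsilyl)octa-4,7-diene-1,6-diol
Product: 13 (4E,6R,7E)-3,3,7-trimethyl-4-(prop-1-en-2-yl)-8-(trimethylsilyl)octa-4,7-diene-1,6-diol
Conditions: tributyl(prop-1-en-2-yl)stannane, Pd(PPh3)4 (10 mol %), CuI (20 mol %), CsF (2 equiv), DMF, 45 °C
Reagents that add atoms: tributyl(prop-1-en-2-yl)stannane, C=C(C)[Sn](CCCC)(CCCC)CCCC
Why: Copper- and fluoride-assisted Stille coupling proceeds with retention at the alkenyl iodide, so the isopropenyl group (C4=C5) ends cis to C8 on C6=C7, and free hydroxyl groups and the trimethylvinylsilane are tolerated.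

Step 8
Reactants: 13 (4E,6R,7E)-3,3,7-trimethyl-4-(prop-1-en-2-yl)-8-(trimethylsilyl)octa-4,7-diene-1,6-diol
Product: 14 (4E,6R,7E)-6-hydroxy-3,3,7-trimethyl-4-(prop-1-en-2-yl)-8-(trimethylsilyl)octa-4,7-dienal
Conditions: TEMPO (10 mol %), PhI(OAc)2 (1.1 equiv), CH2Cl2, 0 °C to rt
Reagents that add atoms: none
Why: Oxoammonium (TEMPO) oxidation is governed by sterics and should take the open primary alcohol in preference to the C8 carbinol flanked by two trisubstituted alkenes, and no lactol can form because C1 and C8 are trans on C6=C7.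

Step 9
Reactants: 14 (4E,6R,7E)-6-hydroxy-3,3,7-trimethyl-4-(prop-1-en-2-yl)-8-(trimethylsilyl)octa-4,7-dienal
Product: 15 (4E,6R,7E)-3,3,7-trimethyl-4-(prop-1-en-2-yl)-8-(trimethylsilyl)-6-(trimethylsilyloxy)octa-4,7-dienal
Conditions: Me3SiCl, imidazole, CH2Cl2, 0 °C; filtration through deactivated silica
Reagents that add atoms: chlorotrimethylsilane, C[Si](C)(C)Cl
Why: Standard O-silylation installs the small helper silyl group that makes the key step aprotic and serves as its chain carrier.

Step 10
Reactants: 15 (4E,6R,7E)-3,3,7-trimethyl-4-(prop-1-en-2-yl)-8-(trimethylsilyl)-6-(trimethylsilyloxy)octa-4,7-dienal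
Product: 17 (2R,6R,7aR)-4,4,7a-trimethyl-2-[(E)-1-(trimethylsilyl)prop-1-en-2-yl]-2,4,5,6,7,7a-hexahydro-1-benzofuran-6-ol, via bicyclic trimethylsilyl ether 16 (not isolated)
Conditions: chiral BINOL-derived N-triflyl imidodiphosphorimidate Brønsted acid (IDPi, 5 mol %), toluene, -78 °C; then Et3N, K2CO3 (cat.), MeOH, 0 °C
Reagents that add atoms: none
Why: Proposed new method: the acid is silylated by 15 to a Me3Si+/chiral-anion pair that silylates the aldehyde oxygen, C4 (the CH2 terminus of the isopropenyl group) then adds to the silyloxocarbenium carbon C3 while the silyl ether oxygen on C8, held against the opposite face of C4=C5 by the cis arrangement of C5 and C8 on C6=C7, captures the tertiary allylic cation growing at C5, and the silyloxonium ion hands Me3Si+ back to the anion, so the helper silyl group travels from O1 to the C3 oxygen and is washed off by methanolysis in the same flask. The closest known reaction types are the Lewis-acid type 2 carbonyl-ene/Prins cyclisation of 5-methylhex-5-enals, oxygen-terminated Prins cascades, and the silylium counter-anion-directed asymmetric allylation and aldol addition of aliphatic aldehydes. The cyclohexane ring closes 6-endo-trig at C4=C5 (exo at C3=O) through a chair and the dihydrofuran ring closes 5-exo-trig at the same alkene, the two attacks being anti across C4=C5. C3 is controlled by the chair, in which the silyloxy group stays equatorial to avoid the axial C1 methyl group; C5 is tied to C3 by that chair plus the anti addition (O1 cis to the C3 oxygen, C5 methyl axial); the absolute sense of the pair is chosen by the chiral anion through the aldehyde face because C8 lies too far from C5 to decide it; and C8 keeps its configuration since its C-O bond is never broken. The step needs attack at C4 only, capture by oxygen faster than proton loss, and no ionisation at C8: the tether length and the tertiary allylic cation fix the regiochemistry, the gem-dimethyl group and the cis C6=C7 geometry pre-organise both closures and forbid any lactol or acetal between O1 and C3, and aprotic low-temperature conditions plus the weakly donating vinylsilane should keep the C8-O bond intact.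

Step 11
Reactants: 17 (2R,6R,7aR)-4,4,7a-trimethyl-2-[(E)-1-(trimethylsilyl)prop-1-en-2-yl]-2,4,5,6,7,7a-hexahydro-1-benzofuran-6-ol
Product: 18 (2R,7aR)-4,4,7a-trimethyl-2-[(E)-1-(trimethylsilyl)prop-1-en-2-yl]-4,5,7,7a-tetrahydro-1-benzofuran-6(2H)-one
Conditions: Dess-Martin periodinane, NaHCO3, CH2Cl2, 0 °C
Reagents that add atoms: none
Why: Buffered Dess-Martin oxidation removes the relay stereocentre at C3 under non-basic conditions, so the beta-alkoxy ketone should not open by retro-oxa-Michael elimination.

Step 12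
Reactants: 18 (2R,7aR)-4,4,7a-trimethyl-2-[(E)-1-(trimethylsilyl)prop-1-en-2-yl]-4,5,7,7a-tetrahydro-1-benzofuran-6(2H)-one
Product: 19 (2R,6S,7aR)-4,4,7a-trimethyl-2-[(E)-1-(trimethylsilyl)prop-1-en-2-yl]-2,4,5,6,7,7a-hexahydro-1-benzofuran-6-ol
Conditions: LiBH(s-Bu)3, THF, -78 °C; then H2O
Reagents that add atoms: none
Why: Hindered-borohydride reduction of a cyclohexanone whose axial trajectory is blocked by the two syn-axial methyl groups on C1 and C5 (the 3,3,5,5-tetramethylcyclohexanone situation) forces equatorial attack and gives the axial 3S alcohol, cis to the C5 methyl group and trans to O1.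

Step 13
Reactants: 19 (2R,6S,7aR)-4,4,7a-trimethyl-2-[(E)-1-(trimethylsilyl)prop-1-en-2-yl]-2,4,5,6,7,7a-hexahydro-1-benzofuran-6-ol
Product: 20 (2R,6S,7aR)-2-[(E)-1-iodoprop-1-en-2-yl]-4,4,7a-trimethyl-2,4,5,6,7,7a-hexahydro-1-benzofuran-6-ol
Conditions: N-iodosuccinimide, MeCN, 0 °C, dark
Reagents that add atoms: N-iodosuccinimide, O=C1CCC(=O)N1I
Why: Electrophilic ipso-iododesilylation in acetonitrile proceeds with retention through the beta-silyl cation, and the vinylsilane should react before the hindered ring alkene C6=C7, which is flanked by two fully substituted carbons.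

Step 14
Reactants: 21 (2E,4E,6E)-2,7-dimethylocta-2,4,6-trienedial
Product: 22 (2E,4E,6E,8E)-2,7-dimethyl-9-(4,4,5,5-tetramethyl-1,3,2-dioxaborolan-2-yl)nona-2,4,6,8-tetraenal
Conditions: bis[(pinacolato)boryl]methane, lithium 2,2,6,6-tetramethylpiperidide, THF, 0 °C; then 21 (2 equiv), -78 °C to rt, dark
Reagents that add atoms: bis[(pinacolato)boryl]methane, CC1(C)OB(CB2OC(C)(C)C(C)(C)O2)OC1(C)C
Why: Boron-Wittig olefination of one aldehyde group (dialdehyde in excess and recovered) adds C11 and gives the E alkenylboronate by syn boron-oxygen elimination from the less crowded adduct.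

Step 15
Reactants: 20 (2R,6S,7aR)-2-[(E)-1-iodoprop-1-en-2-yl]-4,4,7a-trimethyl-2,4,5,6,7,7a-hexahydro-1-benzofuran-6-ol; 22 (2E,4E,6E,8E)-2,7-dimethyl-9-(4,4,5,5-tetramethyl-1,3,2-dioxaborolan-2-yl)nona-2,4,6,8-tetraenal
Product: 23 (3S,5R,8R)-5,8-epoxy-3-hydroxy-5,8-dihydro-12'-apo-beta-caroten-12'-al
Conditions: PdCl2(dppf) (5 mol %), K3PO4 (aq.), THF, rt, degassed, dark
Reagents that add atoms: none
Why: Suzuki-Miyaura coupling of an alkenyl iodide with an alkenylboronate forms C10-C11 with retention on both partners under mildly basic, acid-free conditions that tolerate the free alcohol and the aldehyde and do not epimerise the C8 ether centre.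

Step 16
Reactants: 23 (3S,5R,8R)-5,8-epoxy-3-hydroxy-5,8-dihydro-12'-apo-beta-caroten-12'-al
Product: 24 (3S,5R,8R)-5,8-epoxy-5,8-dihydro-12'-apo-beta-carotene-3,12'-diol
Conditions: NaBH4, MeOH/THF, 0 °C, dark
Reagents that add atoms: none
Why: Borohydride 1,2-reduction of a polyenal gives the primary allylic alcohol without touching the pentaene or any stereocentre.

Compound list
1 | methyl 3,3-dimethylpent-4-enoate | COC(=O)CC(C)(C)C=C | starting material
2 | methyl 3-methyl-3-(1,2,4-trioxolan-3-yl)butanoate (secondary ozonide) | COC(=O)CC(C)(C)C1OCOO1 | intermediate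
3 | methyl 3,3-dimethyl-4-oxobutanoate | COC(=O)CC(C)(C)C=O | intermediate
4 | methyl 3,3-dimethylpent-4-ynoate | COC(=O)CC(C)(C)C#C | intermediate
5 | 3-(trimethylsilyl)prop-2-yn-1-ol | C[Si](C)(C)C#CCO | starting material
6 | 4-methyl-3-(trimethylsilyl)-2,5-dihydro-1,2-oxamagnesole (chelated alkenylmagnesium alkoxide) | CC1=C([Si](C)(C)C)[Mg]OC1 | intermediate
7 | (E)-2-methyl-3-(trimethylsilyl)prop-2-en-1-ol | OC/C(C)=C/[Si](C)(C)C | intermediate
8 | (E)-2-methyl-3-(trimethylsilyl)prop-2-enal | O=C/C(C)=C/[Si](C)(C)C | intermediate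
9 | methylzinc acetylide of 4 | COC(=O)CC(C)(C)C#C[Zn]C | intermediate
10 | methyl (6R,7E)-6-hydroxy-3,3,7-trimethyl-8-(trimethylsilyl)oct-7-en-4-ynoate | COC(=O)CC(C)(C)C#C[C@@H](O)/C(C)=C/[Si](C)(C)C | intermediate
11 | disodium salt of the five-membered alkenylalanate (Al on C6 and on the C8 oxygen, two 2-methoxyethoxy ligands, C3 alkoxide) | [Na+].[Na+].COCCO[Al-]1(OCCOC)O[C@@H](/C(C)=C/[Si](C)(C)C)C=C1C(C)(C)CC[O-] | intermediate
12 | (4Z,6R,7E)-4-iodo-3,3,7-trimethyl-8-(trimethylsilyl)octa-4,7-diene-1,6-diol | OCCC(C)(C)/C(I)=C/[C@@H](O)/C(C)=C/[Si](C)(C)C | intermediate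
13 | (4E,6R,7E)-3,3,7-trimethyl-4-(prop-1-en-2-yl)-8-(trimethylsilyl)octa-4,7-diene-1,6-diol (isopropenyl cis to the carbinol carbon) | OCCC(C)(C)/C(C(C)=C)=C/[C@@H](O)/C(C)=C/[Si](C)(C)C | intermediate
14 | (4E,6R,7E)-6-hydroxy-3,3,7-trimethyl-4-(prop-1-en-2-yl)-8-(trimethylsilyl)octa-4,7-dienal | O=CCC(C)(C)/C(C(C)=C)=C/[C@@H](O)/C(C)=C/[Si](C)(C)C | intermediate
15 | (4E,6R,7E)-3,3,7-trimethyl-4-(prop-1-en-2-yl)-8-(trimethylsilyl)-6-(trimethylsilyloxy)octa-4,7-dienal | O=CCC(C)(C)/C(C(C)=C)=C/[C@@H](O[Si](C)(C)C)/C(C)=C/[Si](C)(C)C | intermediate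
16 | 6-O-trimethylsilyl ether of 17 (2R,6R,7aR) | C[Si](C)(C)/C=C(\C)[C@H]1C=C2C(C)(C)C[C@@H](O[Si](C)(C)C)C[C@@]2(C)O1 | intermediate
17 | (2R,6R,7aR)-4,4,7a-trimethyl-2-[(E)-1-(trimethylsilyl)prop-1-en-2-yl]-2,4,5,6,7,7a-hexahydro-1-benzofuran-6-ol (3R,5R,8R in carotenoid numbering) | C[Si](C)(C)/C=C(\C)[C@H]1C=C2C(C)(C)C[C@@H](O)C[C@@]2(C)O1 | intermediate
18 | (2R,7aR)-4,4,7a-trimethyl-2-[(E)-1-(trimethylsilyl)prop-1-en-2-yl]-4,5,7,7a-tetrahydro-1-benzofuran-6(2H)-one | C[Si](C)(C)/C=C(\C)[C@H]1C=C2C(C)(C)CC(=O)C[C@@]2(C)O1 | intermediate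
19 | (2R,6S,7aR)-4,4,7a-trimethyl-2-[(E)-1-(trimethylsilyl)prop-1-en-2-yl]-2,4,5,6,7,7a-hexahydro-1-benzofuran-6-ol (3S,5R,8R) | C[Si](C)(C)/C=C(\C)[C@H]1C=C2C(C)(C)C[C@H](O)C[C@@]2(C)O1 | intermediate
20 | (2R,6S,7aR)-2-[(E)-1-iodoprop-1-en-2-yl]-4,4,7a-trimethyl-2,4,5,6,7,7a-hexahydro-1-benzofuran-6-ol | I/C=C(\C)[C@H]1C=C2C(C)(C)C[C@H](O)C[C@@]2(C)O1 | intermediate
21 | (2E,4E,6E)-2,7-dimethylocta-2,4,6-trienedial | O=C/C(C)=C/C=C/C=C(\C)C=O | starting material
22 | (2E,4E,6E,8E)-2,7-dimethyl-9-(4,4,5,5-tetramethyl-1,3,2-dioxaborolan-2-yl)nona-2,4,6,8-tetraenal | CC(/C=C/B1OC(C)(C)C(C)(C)O1)=C\C=C\C=C(/C)C=O | intermediate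
23 | (3S,5R,8R)-5,8-epoxy-3-hydroxy-5,8-dihydro-12'-apo-beta-caroten-12'-al | CC(/C=C/C=C(\C)[C@H]1C=C2C(C)(C)C[C@H](O)C[C@@]2(C)O1)=C\C=C\C=C(/C)C=O | intermediate
24 | (3S,5R,8R)-5,8-epoxy-5,8-dihydro-12'-apo-beta-carotene-3,12'-diol | CC(/C=C/C=C(\C)[C@H]1C=C2C(C)(C)C[C@H](O)C[C@@]2(C)O1)=C\C=C\C=C(/C)CO | target

Total steps: 16. Longest linear sequence: 13 steps (1, 2, 5 to 13, 15, 16).

Steps most likely to fail

First, step 10. The chiral anion may not impose a high facial preference in the presence of the C8 centre. Proton loss from the C5 cation (the ene pathway) may outrun capture by the crowded silyl ether oxygen, and the C8-O bond may ionise. The fallback separates the two bond formations and uses known chemistry. It sets out from 14. Me2AlCl (2.2 equiv, CH2Cl2, -78 °C) promotes the type 2 carbonyl-ene cyclisation, which forms the same C3-C4 bond and gives the exocyclic-methylene diol F1. Its C3 epimers are diastereomers, and the one drawn is separated by chromatography. Camphorsulfonic acid (cat., CH2Cl2, -20 °C) then protonates the methylene terminus of the diene, and the C8 hydroxyl closes the dihydrofuran at C5. The equatorial C3 hydroxyl steers the ring conformer, so O1 enters cis to it. This comes back to the route at 17.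

Second, step 7. Oxidative addition and transmetalation at an alkenyl iodide next to a quaternary carbon may be slow, so protodeiodination or homocoupling could take over. The fallback replaces cross-coupling by carbonyl addition and dehydration, and sets out from 12. Et3SiCl/imidazole gives the bis(triethylsilyl) ether F2. Iodine-lithium exchange (t-BuLi, Et2O, -78 °C), transmetalation with CeCl3 and addition to acetone give the tertiary allylic alcohol F3. Syn-elimination with the Burgess reagent gives the protected diene F4. Bu4NF buffered with AcOH removes both silyl ethers and comes back to the route at 13.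

Third, step 5. The unactivated alkyl alkyne may add sluggishly, and enantiofacial control on the alpha-branched silyl enal may be insufficient. The fallback sets C8 by ketone reduction instead of C-C bond formation, and sets out from 4 and 8. Ligand-free addition of 9 (toluene, rt) gives the racemic carbinol F5, and MnO2 oxidation gives the alkenyl alkynyl ketone F6. Corey-Bakshi-Shibata reduction with the (S)-methyl oxazaborolidine and catecholborane at -78 °C (alkenyl as the large group, alkynyl as the small group) comes back to the route at 10.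

Further compounds
F1 | step 10 | 4-[(2R,3E)-2-hydroxy-3-methyl-4-(trimethylsilyl)but-3-en-1-ylidene]-3,3-dimethyl-5-methylidenecyclohexan-1-ol (ring hydroxyl configured as in 17, side chain cis to the methylidene carbon) | C=C1C[C@H](O)CC(C)(C)/C1=C/[C@@H](O)/C(C)=C/[Si](C)(C)C
F2 | step 7 | 1,6-bis-O-triethylsilyl ether of 12 | CC[Si](CC)(CC)OCCC(C)(C)/C(I)=C/[C@@H](O[Si](CC)(CC)CC)/C(C)=C/[Si](C)(C)C
F3 | step 7 | analogue of F2 with 2-hydroxypropan-2-yl in place of iodine | CC[Si](CC)(CC)OCCC(C)(C)/C(C(C)(C)O)=C/[C@@H](O[Si](CC)(CC)CC)/C(C)=C/[Si](C)(C)C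
F4 | step 7 | 1,6-bis-O-triethylsilyl ether of 13 | CC[Si](CC)(CC)OCCC(C)(C)/C(C(C)=C)=C/[C@@H](O[Si](CC)(CC)CC)/C(C)=C/[Si](C)(C)C
F5 | step 5 | racemic methyl (7E)-6-hydroxy-3,3,7-trimethyl-8-(trimethylsilyl)oct-7-en-4-ynoate | COC(=O)CC(C)(C)C#CC(O)/C(C)=C/[Si](C)(C)C
F6 | step 5 | methyl (7E)-3,3,7-trimethyl-6-oxo-8-(trimethylsilyl)oct-7-en-4-ynoate | COC(=O)CC(C)(C)C#CC(=O)/C(C)=C/[Si](C)(C)C
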